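**Strategy.** Germacrane numbering is used: ring C1–C10, methyls on C4 and C10, isopropyl on C7, hydroxyl on C6, ester on C8. The ten-membered ring is cut between C9 and C10, where C8(O)–C9H2–C10(CH3)=C1H is a homoallylic alcohol. A nickel-catalysed reductive alkyne–epoxide macrocyclization of an acyclic methyl-alkynyl epoxide forms C9–C10, closes the ring, sets the (E)-C1=C10 alkene by syn addition and frees only the C8 hydroxyl, C6 remaining silylated. The precursor carries the C6–C7–C8 stereotriad from an auxiliary-controlled syn aldol, an alkenyllithium acylation and a hydroxyl-directed 1,3-anti reduction; esterification with protected p-coumaric acid and desilylation follow.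

Key step: step 9

Remark: anhydrous monomeric chloroacetaldehyde (7) is assumed to be distilled from the commercial material just before use; atom labels C1–C10 in the Why lines follow the germacrane numbering above.

Step 1
Reactants: 1 hexa-1,5-diyne
Product: 3 hepta-1,5-diyne, via lithium hexa-1,5-diyn-1-ide 2 (not isolated)
Conditions: 1 (3 equiv), n-BuLi (1 equiv), THF, −78 °C; MeI, −78 °C to rt; fractional distillation
Reagents that add atoms: iodomethane, CI
Why: Acetylide alkylation: monodeprotonation of one terminal alkyne and SN2 methylation, with excess 1 limiting double methylation and the three diynes separable by boiling point.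

Step 2
Reactants: 3 hepta-1,5-diyne
Product: 5 (1E)-1-iodo-2-methylhept-1-en-5-yne, via dimethyl[(1E)-2-methylhept-1-en-5-yn-1-yl]alumane 4 (not isolated)
Conditions: Me3Al, Cp2ZrCl2 (cat.), CH2Cl2, 0 °C to rt; I2, THF, −30 °C
Reagents that add atoms: trimethylaluminium, C[Al](C)C; iodine, II
Why: Negishi carboalumination adds methyl and aluminium syn across the terminal alkyne only (the internal alkyne reacts far more slowly), and iodinolysis with retention should give the (E)-iodide that fixes the C4=C5 geometry.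

Step 3
Reactants: 6 (4R)-4-benzyl-3-(3-methylbutanoyl)-1,3-oxazolidin-2-one; 7 chloroacetaldehyde
Product: 10 (4R)-4-benzyl-3-[(2R,3R)-4-chloro-3-hydroxy-2-(propan-2-yl)butanoyl]-1,3-oxazolidin-2-one, via Z-dibutylboron enolate 8 (not isolated), via dibutylboron aldolate 9 (not isolated)
Conditions: Bu2BOTf, i-Pr2NEt, CH2Cl2, 0 °C; 7, −78 to 0 °C; pH 7 buffer, MeOH, H2O2, 0 °C
Reagents that add atoms: none
Why: Evans syn aldol: the (Z)-boron enolate reacts through a closed chair transition state on the face away from the benzyl group, which should set C7 and C8 syn with the absolute sense dictated by the (R)-auxiliary.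

Step 4
Reactants: 10 aldol adduct
Product: 11 (2R,3R)-4-chloro-3-hydroxy-N-methoxy-N-methyl-2-(propan-2-yl)butanamide
Conditions: MeNH(OMe)·HCl, AlMe3, CH2Cl2, −20 to 0 °C
Reagents that add atoms: N,O-dimethylhydroxylamine hydrochloride, Cl.CNOC
Why: Weinreb amide formation by aluminium amide transamination, assisted by chelation of the free β-hydroxyl, should release the auxiliary without touching C7 or C8.

Step 5
Reactants: 11 Weinreb amide; 5 (1E)-1-iodo-2-methylhept-1-en-5-yne
Product: 15 (2R,3R,5E)-1-chloro-2-hydroxy-6-methyl-3-(propan-2-yl)undec-5-en-9-yn-4-one, via E-alkenyllithium 12 (not isolated), via chloromagnesium alkoxide 13 (not isolated), via tetrahedral adduct 14 (not isolated)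
Conditions: 11, i-PrMgCl, THF, −78 °C; separately 5, t-BuLi (2 equiv), Et2O, −78 °C; combine, −78 to −40 °C; aq. NH4Cl
Reagents that add atoms: none
Why: Iodine–lithium exchange with retention gives the (E)-alkenyllithium, which adds once to the Weinreb amide because the N-methoxy chelate holds the tetrahedral adduct until work-up, while the magnesium alkoxide saves organolithium and suppresses epoxide closure (Weinreb ketone synthesis).

Step 6
Reactants: 15 β-hydroxy enone
Product: 17 (2R,3S,4S,5E)-1-chloro-6-methyl-3-(propan-2-yl)undec-5-en-9-yne-2,4-diol, via alkoxydiacetoxyborohydride 16 (not isolated)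
Conditions: Me4NBH(OAc)3, MeCN/AcOH, −30 °C
Reagents that add atoms: none
Why: Evans–Saksena reduction: the C8 hydroxyl exchanges onto boron and hydride is delivered intramolecularly through a chair transition state, which should set C6 1,3-anti to C8 without conjugate reduction of the enone.

Step 7
Reactants: 17 chloro diol
Product: 18 (3S,4S,5E)-2,6-dimethyl-3-[(2R)-oxiran-2-yl]undec-5-en-9-yn-4-ol
Conditions: K2CO3, MeOH, 0 °C to rt
Reagents that add atoms: none
Why: Intramolecular Williamson reaction of the chlorohydrin (3-exo-tet, expected to outrun attack of the C6 alkoxide on C9) closes the epoxide with retention at C8 because only the C9–Cl bond is broken.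

Step 8
Reactants: 18 epoxy alcohol
Product: 19 triethyl{[(3R,4S,5E)-2,6-dimethyl-3-[(2R)-oxiran-2-yl]undec-5-en-9-yn-4-yl]oxy}silane
Conditions: TESCl, imidazole, DMF, 0 °C to rt
Reagents that add atoms: chlorotriethylsilane, CC[Si](Cl)(CC)CC
Why: Silyl ether formation at the only free hydroxyl under neutral imidazole conditions should leave the epoxide intact and marks O6 as different from the O8 that the ring closure releases.

Step 9
Reactants: 19 silylated alkynyl epoxide
Product: 21 (1S,3E,7E,9S,10R)-3,7-dimethyl-10-(propan-2-yl)-9-[(triethylsilyl)oxy]cyclodeca-3,7-dien-1-ol, via O8-diethylborinate 20 (not isolated)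
Conditions: 19 by syringe pump into Ni(cod)2 (0.3 equiv, zerovalent nickel), PBu3 (0.6 equiv), Et3B (3 equiv), toluene, 60 °C, final 0.003 M; aqueous work-up
Reagents that add atoms: none
Why: Proposed new method: zerovalent nickel carrying PBu3 and the alkyne should add oxidatively to the CH2–O bond of the epoxide (SN2-type attack at C9), the alkyne then inserts syn into the Ni–C9 bond to make C9–C10, and Et3B passes boron to O8 and ethyl to nickel, whose β-hydride elimination (loss of ethene) and C–H reductive elimination put hydrogen on C1 cis to C9. The closest known reaction type is the nickel-catalysed reductive coupling of alkynes with monosubstituted epoxides, known intermolecularly and in small-ring cyclizations that leave the alkene exocyclic, together with the nickel-catalysed alkyne–aldehyde reductive macrocyclization; a ten-membered ring with the new alkene inside the ring is the untested extension. The ten-membered carbocycle closes endo with respect to the alkyne (C1 and C10 in the ring) and endo with respect to the epoxide (C8 and C9 in the ring). No stereocenter is formed: C8 keeps its configuration because its C–O bond is untouched, and the (E)-C1=C10 geometry follows from the syn addition of C9 and H. The step needs bonding at C10 rather than C1, at C9 rather than C8, and ring closure rather than oligomerization: the small phosphine directs carbon to the less hindered methyl-bearing alkyne carbon and the alternative nine-membered ring with an (E)-alkene is more strained, the epoxide offers one unhindered CH2 terminus, and slow addition at high dilution of a chain pre-folded by its (E)-C4=C5 alkene favours cyclization. The pathway is polar, so no C9 radical can attack C4=C5 in a 5-exo mode.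

Step 10
Reactants: 22 (E)-p-coumaric acid
Product: 24 (2E)-3-{4-[(tert-butyldimethylsilyl)oxy]phenyl}prop-2-enoic acid, via bis-silylated coumarate 23 (not isolated)
Conditions: TBSCl (2.2 equiv), imidazole, DMF, rt; then K2CO3 (cat.), THF/H2O, rt; work-up at pH 4
Reagents that add atoms: tert-butyl(chloro)dimethylsilane, CC(C)(C)[Si](C)(C)Cl
Why: Silyl protection of phenol and acid followed by selective hydrolysis of the labile silyl ester should leave only the phenol masked.

Step 11
Reactants: 21 macrocyclic alcohol; 24 silyl-protected coumaric acid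
Product: 26 (1S,3E,7E,9S,10R)-3,7-dimethyl-10-(propan-2-yl)-9-[(triethylsilyl)oxy]cyclodeca-3,7-dien-1-yl (2E)-3-{4-[(tert-butyldimethylsilyl)oxy]phenyl}prop-2-enoate, via mixed trichlorobenzoic anhydride 25 (not isolated)
Conditions: 24, 2,4,6-trichlorobenzoyl chloride, Et3N, THF, rt; then 21, DMAP, toluene, rt to 40 °C
Reagents that add atoms: none
Why: Yamaguchi esterification through the mixed anhydride and an acylpyridinium should acylate the hindered secondary C8 hydroxyl, the only free hydroxyl, without alkene isomerization.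

Step 12
Reactants: 26 bis-silylated ester
Product: 27 (1S,3E,7E,9S,10S)-9-hydroxy-3,7-dimethyl-10-(propan-2-yl)cyclodeca-3,7-dien-1-yl (2E)-3-(4-hydroxyphenyl)prop-2-enoate (CNP0178839.1)
Conditions: TBAF, AcOH (1:1), THF, 0 °C to rt
Reagents that add atoms: none
Why: Desilylation by fluoride removes both silyl ethers, and the acetic acid buffer keeps the medium near neutral so that neither 1,3-acyl migration from O8 to O6 nor acid-induced transannular cyclization of the 1,5-diene should occur.

**Compound list**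

1 | hexa-1,5-diyne | C#CCCC#C | starting material
2 | lithium hexa-1,5-diyn-1-ide | [Li]C#CCCC#C | intermediate (not isolated)
3 | hepta-1,5-diyne | CC#CCCC#C | intermediate
4 | dimethyl[(1E)-2-methylhept-1-en-5-yn-1-yl]alumane | CC#CCC/C(C)=C/[Al](C)C | intermediate (not isolated)
5 | (1E)-1-iodo-2-methylhept-1-en-5-yne | CC#CCC/C(C)=C/I | intermediate
6 | (4R)-4-benzyl-3-(3-methylbutanoyl)-1,3-oxazolidin-2-one | CC(C)CC(=O)N1[C@H](Cc2ccccc2)COC1=O | starting material
7 | chloroacetaldehyde | O=CCCl | starting material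
8 | (4R)-4-benzyl-3-[(1Z)-1-[(dibutylboranyl)oxy]-3-methylbut-1-en-1-yl]-1,3-oxazolidin-2-one | CC(C)/C=C(\OB(CCCC)CCCC)N1[C@H](Cc2ccccc2)COC1=O | intermediate (not isolated)
9 | (4R)-4-benzyl-3-[(2R,3R)-4-chloro-3-[(dibutylboranyl)oxy]-2-(propan-2-yl)butanoyl]-1,3-oxazolidin-2-one | O=C1OC[C@@H](Cc2ccccc2)N1C(=O)[C@H](C(C)C)[C@@H](OB(CCCC)CCCC)CCl | intermediate (not isolated)
10 | (4R)-4-benzyl-3-[(2R,3R)-4-chloro-3-hydroxy-2-(propan-2-yl)butanoyl]-1,3-oxazolidin-2-one | O=C1OC[C@@H](Cc2ccccc2)N1C(=O)[C@H](C(C)C)[C@@H](O)CCl | intermediate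
11 | (2R,3R)-4-chloro-3-hydroxy-N-methoxy-N-methyl-2-(propan-2-yl)butanamide | CON(C)C(=O)[C@H](C(C)C)[C@@H](O)CCl | intermediate
12 | [(1E)-2-methylhept-1-en-5-yn-1-yl]lithium | CC#CCC/C(C)=C/[Li] | intermediate (not isolated)
13 | chloromagnesium alkoxide of 11 | CON(C)C(=O)[C@H](C(C)C)[C@@H](O[Mg]Cl)CCl | intermediate (not isolated)
14 | lithium N-methoxy-N-methyl hemiaminal alkoxide from 12 and 13 (tetrahedral adduct, new carbon unassigned) | CON(C)C(O[Li])(/C=C(\C)CCC#CC)[C@H](C(C)C)[C@@H](O[Mg]Cl)CCl | intermediate (not isolated)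
15 | (2R,3R,5E)-1-chloro-2-hydroxy-6-methyl-3-(propan-2-yl)undec-5-en-9-yn-4-one | C/C(CCC#CC)=C\C(=O)[C@H](C(C)C)[C@@H](O)CCl | intermediate
16 | tetramethylammonium diacetoxy(hydrido)borate ester of the C8 hydroxyl of 15 | C/C(CCC#CC)=C\C(=O)[C@H](C(C)C)[C@@H](O[BH-](OC(C)=O)OC(C)=O)CCl.C[N+](C)(C)C | intermediate (not isolated)
17 | (2R,3S,4S,5E)-1-chloro-6-methyl-3-(propan-2-yl)undec-5-en-9-yne-2,4-diol | C/C(CCC#CC)=C\[C@H](O)[C@H](C(C)C)[C@@H](O)CCl | intermediate
18 | (3S,4S,5E)-2,6-dimethyl-3-[(2R)-oxiran-2-yl]undec-5-en-9-yn-4-ol | C/C(CCC#CC)=C\[C@H](O)[C@H](C(C)C)[C@@H]1CO1 | intermediate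
19 | triethyl{[(3R,4S,5E)-2,6-dimethyl-3-[(2R)-oxiran-2-yl]undec-5-en-9-yn-4-yl]oxy}silane | C/C(CCC#CC)=C\[C@H](O[Si](CC)(CC)CC)[C@H](C(C)C)[C@@H]1CO1 | intermediate
20 | (1S,3E,7E,9S,10R)-3,7-dimethyl-10-(propan-2-yl)-9-[(triethylsilyl)oxy]cyclodeca-3,7-dien-1-yl diethylborinate | C/C1=C\[C@H](O[Si](CC)(CC)CC)[C@H](C(C)C)[C@@H](OB(CC)CC)C/C(C)=C/CC1 | intermediate (not isolated)
21 | (1S,3E,7E,9S,10R)-3,7-dimethyl-10-(propan-2-yl)-9-[(triethylsilyl)oxy]cyclodeca-3,7-dien-1-ol | C/C1=C\[C@H](O[Si](CC)(CC)CC)[C@H](C(C)C)[C@@H](O)C/C(C)=C/CC1 | intermediate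
22 | (2E)-3-(4-hydroxyphenyl)prop-2-enoic acid (p-coumaric acid) | O=C(O)/C=C/c1ccc(O)cc1 | starting material
23 | tert-butyldimethylsilyl (2E)-3-{4-[(tert-butyldimethylsilyl)oxy]phenyl}prop-2-enoate | CC(C)(C)[Si](C)(C)OC(=O)/C=C/c1ccc(O[Si](C)(C)C(C)(C)C)cc1 | intermediate (not isolated)
24 | (2E)-3-{4-[(tert-butyldimethylsilyl)oxy]phenyl}prop-2-enoic acid | CC(C)(C)[Si](C)(C)Oc1ccc(/C=C/C(=O)O)cc1 | intermediate
25 | (2E)-3-{4-[(tert-butyldimethylsilyl)oxy]phenyl}prop-2-enoic 2,4,6-trichlorobenzoic anhydride | CC(C)(C)[Si](C)(C)Oc1ccc(/C=C/C(=O)OC(=O)c2c(Cl)cc(Cl)cc2Cl)cc1 | intermediate (not isolated)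
26 | (1S,3E,7E,9S,10R)-3,7-dimethyl-10-(propan-2-yl)-9-[(triethylsilyl)oxy]cyclodeca-3,7-dien-1-yl (2E)-3-{4-[(tert-butyldimethylsilyl)oxy]phenyl}prop-2-enoate | C/C1=C\[C@H](O[Si](CC)(CC)CC)[C@H](C(C)C)[C@@H](OC(=O)/C=C/c2ccc(O[Si](C)(C)C(C)(C)C)cc2)C/C(C)=C/CC1 | intermediate
27 | (1S,3E,7E,9S,10S)-9-hydroxy-3,7-dimethyl-10-(propan-2-yl)cyclodeca-3,7-dien-1-yl (2E)-3-(4-hydroxyphenyl)prop-2-enoate | C/C1=C\[C@H](O)[C@H](C(C)C)[C@@H](OC(=O)/C=C/c2ccc(O)cc2)C/C(C)=C/CC1 | target

**Step count.** Total: 12 steps. Longest linear sequence: 9 steps (1, 2, 5, 6, 7, 8, 9, 11, 12; the branch 3, 4, 5–9, 11, 12 is equally long).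

**Steps most likely to fail**

Step 9 (proposed new method). The ring closure may lose to oligomerization, the alkyne may insert with the opposite regiochemistry to give a nine-membered ring, or the borane may isomerize the epoxide before coupling. The fallback closes the same bond with stoichiometric reagents of known reaction types, only the ring size being untested. It sets out from 17. Hydrozirconation of the 2-alkyne with excess Cp2Zr(H)Cl (the two hydroxyls are first converted into zirconium alkoxides; equilibration places zirconium on the methyl-bearing carbon) and iodinolysis should give (2R,3S,4S,5E,9E)-1-chloro-10-iodo-6-methyl-3-(propan-2-yl)undeca-5,9-diene-2,4-diol F1. K2CO3 in MeOH should close the epoxide to (3S,4S,5E,9E)-10-iodo-2,6-dimethyl-3-[(2R)-oxiran-2-yl]undeca-5,9-dien-4-ol F2, and TESCl with imidazole should give its triethylsilyl ether F3. Iodine–lithium exchange with t-BuLi at −78 °C in Et2O/THF at high dilution should give the (E)-alkenyllithium F4, and addition of BF3·OEt2 should then trigger SN2 opening of the epoxide at its CH2 terminus by the alkenyllithium. Aqueous work-up comes back to the route at 21.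

Step 5. The basic organolithium conditions may close the chlorohydrin alkoxide to the epoxide (which would remove the hydroxyl needed to direct step 6), cause retro-aldol cleavage, or leave the hindered amide unreacted. The fallback replaces the acylation by a chromium-mediated aldehyde coupling and sets out from 11. Silylation (TESOTf, 2,6-lutidine) should give (2R,3R)-4-chloro-N-methoxy-N-methyl-2-(propan-2-yl)-3-[(triethylsilyl)oxy]butanamide F5, and i-Bu2AlH reduction the aldehyde (2R,3R)-4-chloro-2-(propan-2-yl)-3-[(triethylsilyl)oxy]butanal F6. Nozaki–Hiyama–Kishi coupling of F6 with 5 (CrCl2, NiCl2 cat., DMSO) should give (2R,3S,5E)-1-chloro-6-methyl-3-(propan-2-yl)-2-[(triethylsilyl)oxy]undec-5-en-9-yn-4-ol F7 as a mixture at the new carbinol. Dess–Martin oxidation should converge this on (2R,3R,5E)-1-chloro-6-methyl-3-(propan-2-yl)-2-[(triethylsilyl)oxy]undec-5-en-9-yn-4-one F8, and HF·pyridine should remove the silyl group, coming back to the route at 15.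

Step 3. Chloroacetaldehyde may polymerize or carry water, so that the boron enolate is quenched or converts poorly. The fallback uses a stable aldehyde and installs chlorine afterwards; it sets out from 6. The same boron enolate is combined with commercial (tert-butyldimethylsilyloxy)acetaldehyde to give (4R)-4-benzyl-3-[(2R,3R)-4-[(tert-butyldimethylsilyl)oxy]-3-hydroxy-2-(propan-2-yl)butanoyl]-1,3-oxazolidin-2-one F9. HF·pyridine should give (4R)-4-benzyl-3-[(2R,3R)-3,4-dihydroxy-2-(propan-2-yl)butanoyl]-1,3-oxazolidin-2-one F10, and selective chlorination of the primary hydroxyl (PPh3, N-chlorosuccinimide, 0 °C) comes back to the route at 10.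

Further compounds
F1 | step 9 | (2R,3S,4S,5E,9E)-1-chloro-10-iodo-6-methyl-3-(propan-2-yl)undeca-5,9-diene-2,4-diol | C/C(CC/C=C(\C)I)=C\[C@H](O)[C@H](C(C)C)[C@@H](O)CCl
F2 | step 9 | (3S,4S,5E,9E)-10-iodo-2,6-dimethyl-3-[(2R)-oxiran-2-yl]undeca-5,9-dien-4-ol | C/C(CC/C=C(\C)I)=C\[C@H](O)[C@H](C(C)C)[C@@H]1CO1
F3 | step 9 | triethyl{[(3R,4S,5E,9E)-10-iodo-2,6-dimethyl-3-[(2R)-oxiran-2-yl]undeca-5,9-dien-4-yl]oxy}silane | C/C(CC/C=C(\C)I)=C\[C@H](O[Si](CC)(CC)CC)[C@H](C(C)C)[C@@H]1CO1
F4 | step 9 | (E)-alkenyllithium from F3 (lithium in place of iodine on C10) | C/C(CC/C=C(\C)[Li])=C\[C@H](O[Si](CC)(CC)CC)[C@H](C(C)C)[C@@H]1CO1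
F5 | step 5 | (2R,3R)-4-chloro-N-methoxy-N-methyl-2-(propan-2-yl)-3-[(triethylsilyl)oxy]butanamide | CON(C)C(=O)[C@H](C(C)C)[C@@H](O[Si](CC)(CC)CC)CCl
F6 | step 5 | (2R,3R)-4-chloro-2-(propan-2-yl)-3-[(triethylsilyl)oxy]butanal | O=C[C@H](C(C)C)[C@@H](O[Si](CC)(CC)CC)CCl
F7 | step 5 | (2R,3S,5E)-1-chloro-6-methyl-3-(propan-2-yl)-2-[(triethylsilyl)oxy]undec-5-en-9-yn-4-ol (both C4 epimers) | C/C(CCC#CC)=C\C(O)[C@H](C(C)C)[C@@H](O[Si](CC)(CC)CC)CCl
F8 | step 5 | (2R,3R,5E)-1-chloro-6-methyl-3-(propan-2-yl)-2-[(triethylsilyl)oxy]undec-5-en-9-yn-4-one | C/C(CCC#CC)=C\C(=O)[C@H](C(C)C)[C@@H](O[Si](CC)(CC)CC)CCl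
F9 | step 3 | (4R)-4-benzyl-3-[(2R,3R)-4-[(tert-butyldimethylsilyl)oxy]-3-hydroxy-2-(propan-2-yl)butanoyl]-1,3-oxazolidin-2-one | O=C1OC[C@@H](Cc2ccccc2)N1C(=O)[C@H](C(C)C)[C@@H](O)CO[Si](C)(C)C(C)(C)C
F10 | step 3 | (4R)-4-benzyl-3-[(2R,3R)-3,4-dihydroxy-2-(propan-2-yl)butanoyl]-1,3-oxazolidin-2-one | O=C1OC[C@@H](Cc2ccccc2)N1C(=O)[C@H](C(C)C)[C@@H](O)CO
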